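## Structural features

The target is an open-chain diester on one benzene ring. C1 of a 3-hydroxy-4,5-dimethoxyphenyl ring carries a 1-acyloxypropyl chain, the acyl group is a (Z)-2-(acyloxymethyl)but-2-enoyl unit, and its CH2–O is esterified by angelic acid, (Z)-2-methylbut-2-enoic acid. The only stereocentre is the benzylic carbinol carbon (S). It has no stereogenic neighbour, but it lies between an electron-rich ring and an acyloxy leaving group, so it can ionise (racemisation, elimination to the propenylarene) under protic or Lewis acid and is open to hydrogenolysis. Both trisubstituted alkenes have the less stable geometry, with the β-methyl group cis to the carbonyl, and drift to E under nucleophilic catalysts, radicals, metal hydrides or strong acid. The central unit is an acyloxymethyl acrylate, an allylic ester of the Morita–Baylis–Hillman type, which amines, phosphines and low-valent metals attack by SN2′ displacement or ionisation. The ring holds three adjacent oxygens of which only the one at C3 is free, and that phenol is sensitive to oxidants once formed. The difficulty is therefore the order of events, not the small skeleton: one ring oxygen must be told apart from two others in the presence of two Z-enoates, an SN2′-prone allylic ester and a labile benzylic ester, without a chain of protecting groups. The key step uses the substitution pattern of the ring: in the 3,4-dimethoxyphenyl analogue C2–H lies between the chain and a methoxy group, C6–H lies next to the branched C1 substituent, and only C5–H, flanked by the C4 methoxy group alone, is open to a sterically governed catalyst. That carbon is C3 of the target ring.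

## Logic of the disconnections

14 ⇒ 12. The ring C3–O bond is traced back to a C3–B bond (forward through 13). A boronate stands in for the phenol until the last step, so no phenol protecting group is carried and the oxygen appears exactly where boron was. The forward step needs an oxidant that attacks boron faster than the two enoates or the new phenol, and that is neither basic nor strongly acidic.

12 ⇒ 10 + 11. The C3–B bond is cut back to the C–H bond of 10. This removes the whole problem of differentiating three ring oxygens, because the aryl part becomes a plain veratryl unit. The demand is heavy: one of three aryl C–H bonds must react, at a site next to a methoxy group, while two conjugated alkenes, an allylic ester and a benzylic ester are left alone.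

10 ⇒ 7 + 8. The acyl–O bond of the outer ester is cut. 8 brings its Z alkene ready-made and 7 is a primary allylic alcohol. The acylation must not let the Z-acyl group relax to E and must not use a nucleophile that adds to the acrylate of 7.

7 ⇒ 5. The C2–CH2 and C3–H bonds of the butenoate are cut, which returns the trisubstituted Z alkene to a linear alkyne. The hydroxymethyl group and the geometry then both come from one syn addition of H–Al across the triple bond and capture of the C–Al bond of 6 by a one-carbon aldehyde. The forward step needs conjugate hydride delivery in preference to carbonyl reduction, and C–C bond formation with retention at C2.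

5 ⇒ 2 + 3. The acyl–O bond of the benzylic ester is cut (forward through 4). The pieces are a one-step alcohol and a purchasable acid. The acid, not the alcohol, must be activated, so that the C–O bond at the stereocentre is never broken.

2 ⇒ 1. The C–H bond at the carbinol carbon is cut, leaving a prochiral aryl ethyl ketone. The forward reduction must distinguish the aryl from the ethyl flank of the carbonyl to set the S configuration.

## Other disconnections considered

Alternative 1: The cut is the benzylic C–O bond, made together with the stereocentre.
- **Forward key step:** the carboxylate of the complete acid A1, (Z)-2-{[(Z)-2-methylbut-2-enoyloxy]methyl}but-2-enoic acid, would attack the aryl-bearing end of a chiral π-allyl metal complex generated from the silyl-protected cinnamyl chloride A2. This would give the branched 1-arylallyl ester A3. Saturation of the vinyl group and desilylation would finish.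
- **In its favour:** the plan is convergent, and the C–O bond and the configuration arise in one catalyst-controlled event. The acid serves as a nucleophile, so its carbonyl is never activated. On this point it is better than the chosen plan, whose steps 2 and 4 both pass through activated acyl species.
- **Against it here:** A1 is itself an allylic ester, so a low-valent allyl-forming metal can ionise its acyloxymethyl group as well as the chloride of A2. A3 is a benzylic and allylic ester on an electron-rich ring, which can re-ionise and drift to the linear conjugated isomer with loss of regio- and enantiopurity. The vinyl group must then be hydrogenated without touching two conjugated alkenes and without hydrogenolysis of the doubly activated C–O bond. The phenol must be carried as a silyl ether from a pre-oxygenated arene.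
- **Comparison:** A1 would need about four steps from 3 and 8 by way of a cleavable ester, A2 about four, and three more follow the coupling, so the count is near eleven against six. In catalytic control of the stereocentre the two plans are equal. The chosen plan separates reduction from acylation with retention and so never forms a cationic or metal-bound benzylic carbon.

Alternative 2: The cut is the C2–CH2 bond of the central butenoate, made on a benzylic ester whose ring already holds the silyl-protected oxygen.
- **Forward key step:** the iBu2AlH–N-methylmorpholine N-oxide complex would add hydride to C3 of the but-2-ynoate A4, and formaldehyde would capture the α-alumino acrylate to give the Z-hydroxymethyl butenoate A5. Angeloylation and desilylation would follow.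
- **In its favour:** every step is of a well-tried type, the ring oxygen is fixed by the starting material, and nothing depends on the site-selectivity of a late C–H functionalisation. In predictability it is the better plan.
- **Against it:** it needs a dearer, pre-oxygenated aryl building block. The silyl group must be put on, must survive aluminium reagents and hot acylation, and must then be removed with fluoride in the presence of an SN2′-prone allylic ester.
- **Comparison:** the bond construction is the one that step 3 of the chosen route applies to 5, so on the making of the Z alkene the two plans are equal. With an asymmetric ethylation of the protected aldehyde the count would be about six steps, also equal. The chosen plan gains only a commodity ketone and freedom from protecting groups, and pays with a riskier last C–H step. The fallback to the key step is this sequence with a sturdier silyl group.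

Alternative 3: The cut is the bond between ring C1 and the carbinol carbon.
- **Forward key step:** the racemic 1-chloropropyl ester A6, itself two steps from A1, would couple with the arylzinc bromide A7 under NiBr2·glyme and a chiral bis(oxazoline). The nickel catalyst would abstract chloride to give an α-acyloxyalkyl radical, which recombines with the chiral aryl–nickel species, so both enantiomers of A6 converge on the silyl-protected target A8. Desilylation would finish.
- **In its favour:** it needs no chiral alcohol and no acylation of a hindered carbinol, and it forms the C–C bond and the stereocentre together from racemic material. In convergence it is better than the chosen plan, and in catalytic control of the stereocentre its equal.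
- **Against it here:** A6 joins an α-chloroalkyl ester to an allylic ester and two Michael acceptors, so low-valent nickel can also ionise the allylic acyloxy group, and the radical or the arylzinc can add to the enoates. The acid chloride needed for A6 brings back activation of a Z-configured acid. A7 needs a pre-oxygenated, protected aryl halide, and a desilylation remains.
- **Comparison:** the count would be about ten to eleven steps against six. The enantioselectivity would depend on an ester far more functionalised than the simple ones for which this coupling is established, whereas the transfer hydrogenation of the chosen plan meets an ordinary aryl ethyl ketone.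

Key step: step 5

Remark on the chemistry: ring carbons are numbered as in each compound's own name, so C5 of the 3,4-dimethoxyphenyl ring of 10 becomes C3 of the 3-hydroxy-4,5-dimethoxyphenyl ring of 14; Oxone is taken as the triple salt 2KHSO5·KHSO4·K2SO4, of which KHSO5 reacts.

## Route

Step 1  
Reactants: 1 1-(3,4-dimethoxyphenyl)propan-1-one  
Product: 2 (S)-1-(3,4-dimethoxyphenyl)propan-1-ol  
Conditions: RuCl(p-cymene)[(S,S)-TsDPEN] (1 mol%), HCO2H–Et3N (5:2), 35 °C  
Reagents that add atoms: none  
Why: Noyori-type asymmetric transfer hydrogenation: the divalent ruthenium hydride with the (S,S)-diamine passes H− from Ru and H+ from N–H to the C=O in a six-membered outer-sphere transition state, and the CH/π contact between the η6-cymene and the aryl ring orients the ketone so that hydride enters the Re face, which gives the S carbinol.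

Step 2  
Reactants: 2 (S)-1-(3,4-dimethoxyphenyl)propan-1-ol, 3 but-2-ynoic acid  
Product: 5 (S)-1-(3,4-dimethoxyphenyl)propyl but-2-ynoate, via O-but-2-ynoyl dicyclohexylisourea 4 (not isolated)  
Conditions: DCC (1.3 equiv), DMAP (5 mol%), CH2Cl2, −20 → 0 °C  
Reagents that add atoms: none  
Why: Steglich esterification: the acid adds to DCC to give 4 and DMAP relays the acyl group to the alcohol as an acylpyridinium ion; only the acid is activated, so the C–O bond at the stereocentre stays intact and S is kept, while the low temperature and small DMAP charge hold back conjugate addition to the ynoate.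

Step 3  
Reactants: 5 (S)-1-(3,4-dimethoxyphenyl)propyl but-2-ynoate  
Product: 7 (S)-1-(3,4-dimethoxyphenyl)propyl (Z)-2-(hydroxymethyl)but-2-enoate, via α-diisobutylalumino enoate 6 (not isolated)  
Conditions: iBu2AlH (1.3 equiv), N-methylmorpholine N-oxide (1.3 equiv), THF, 0 °C; then 5, 0 °C; then CH2O (gas), 0 °C → rt; aq. KNaC4H4O6  
Reagents that add atoms: formaldehyde, `C=O`  
Why: Vinylalumination (conjugate hydroalumination of an alkynoate, then aldol-type capture): the amine oxide complex tempers the hydride so that it adds to C3 and aluminium to C2 in a syn sense, and the C–Al bond of 6 adds to formaldehyde with retention, which leaves the C3 methyl cis to the ester (Z); no bond to the carbinol carbon is touched.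

Step 4  
Reactants: 7 (S)-1-(3,4-dimethoxyphenyl)propyl (Z)-2-(hydroxymethyl)but-2-enoate, 8 angelic acid [(Z)-2-methylbut-2-enoic acid]  
Product: 10 (S)-1-(3,4-dimethoxyphenyl)propyl (Z)-2-{[(Z)-2-methylbut-2-enoyloxy]methyl}but-2-enoate, via angelic trichlorobenzoic mixed anhydride 9 (not isolated)  
Conditions: 8, 2,4,6-Cl3C6H2COCl, Et3N, toluene, rt; then 7, 75 °C  
Reagents that add atoms: none  
Why: Yamaguchi-type mixed-anhydride acylation run without DMAP, the usual way to angelates: 7 attacks the angeloyl carbonyl of 9 because the aroyl carbonyl is screened by two ortho chlorines, and with no nucleophilic catalyst present there is no addition–elimination path for Z→E isomerisation and no SN2′ attack on the acyloxymethyl acrylate.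

Step 5  
Reactants: 10 (S)-1-(3,4-dimethoxyphenyl)propyl (Z)-2-{[(Z)-2-methylbut-2-enoyloxy]methyl}but-2-enoate, 11 bis(pinacolato)diboron  
Product: 12 (S)-1-[3,4-dimethoxy-5-(4,4,5,5-tetramethyl-1,3,2-dioxaborolan-2-yl)phenyl]propyl (Z)-2-{[(Z)-2-methylbut-2-enoyloxy]methyl}but-2-enoate  
Conditions: [Ir(cod)OMe]2 (3 mol%), 4,4'-di-tert-butyl-2,2'-bipyridine (dtbpy, 6 mol%), 11 (1.5 equiv), THF, 80 °C, sealed tube  
Reagents that add atoms: none  
Why: Iridium-catalysed aromatic C–H borylation, the closest known reaction type being the sterically governed borylation of substituted arenes with 11 and a bipyridine ligand. The precatalyst, the ligand and 11 give the 16-electron trivalent iridium tris(boryl) complex (dtbpy)Ir(Bpin)3, which cleaves one aryl C–H bond by oxidative addition to a pentavalent iridium aryl hydride, eliminates the aryl–B bond reductively and is restored by 11 with release of HBpin. No ring is closed and no stereocentre is formed; the S carbinol carbon is a spectator, since no bond to it is made or broken. The step needs site-selectivity among three aryl C–H bonds and the substrate supplies it: C2–H has two ortho neighbours (chain and C3 methoxy), C6–H is ortho to the branched sp3 carbon bearing ethyl and acyloxy groups, and only C5–H has a single small ortho neighbour, the C4 methoxy group, whose methyl can turn out of the ring plane. Because the other two C–H bonds are blocked, a second borylation of the ring cannot follow. Chemoselectivity is also needed: the crowded tris(boryl) centre inserts poorly into trisubstituted electron-poor alkenes and, being trivalent, does not add oxidatively to allylic or benzylic C–O bonds, so both Z-enoates and both activated esters should pass unchanged. The methoxy-flanked site reacts more slowly than an unhindered one, hence the raised loading and 80 °C.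

Step 6  
Reactants: 12 (S)-1-[3,4-dimethoxy-5-(4,4,5,5-tetramethyl-1,3,2-dioxaborolan-2-yl)phenyl]propyl (Z)-2-{[(Z)-2-methylbut-2-enoyloxy]methyl}but-2-enoate  
Product: 14 (S)-1-(3-hydroxy-4,5-dimethoxyphenyl)propyl (Z)-2-{[(Z)-2-methylbut-2-enoyloxy]methyl}but-2-enoate, via aryl pinacol borate 13 (not isolated)  
Conditions: Oxone (2KHSO5·KHSO4·K2SO4; 1.0 equiv KHSO5), acetone–H2O (1:1), 0 °C, 10 min; then aq. NaHSO3  
Reagents that add atoms: potassium peroxymonosulfate (KHSO5), `[K+].[O-]S(=O)(=O)OO`  
Why: Ipso-oxidation of an arylboronate: peroxymonosulfate adds to boron, the aryl group shifts from B to O with loss of sulfate, and water cleaves the borate 13, so oxygen takes exactly the place of boron; the unbuffered acidic medium forms little dioxirane from acetone and attack at boron is fast at 0 °C, so the two electron-poor trisubstituted alkenes and the esters should survive.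

## Compound list

```
1 | 1-(3,4-dimethoxyphenyl)propan-1-one | CCC(=O)c1ccc(OC)c(OC)c1 | starting material
2 | (S)-1-(3,4-dimethoxyphenyl)propan-1-ol | O[C@@H](CC)c1ccc(OC)c(OC)c1 | intermediate
3 | but-2-ynoic acid | CC#CC(=O)O | starting material
4 | O-(but-2-ynoyl)-N,N'-dicyclohexylisourea | CC#CC(=O)OC(=NC1CCCCC1)NC1CCCCC1 | intermediate (not isolated)
5 | (S)-1-(3,4-dimethoxyphenyl)propyl but-2-ynoate | CC#CC(=O)O[C@@H](CC)c1ccc(OC)c(OC)c1 | intermediate
6 | (S)-1-(3,4-dimethoxyphenyl)propyl (E)-2-(diisobutylalumanyl)but-2-enoate (H and Al cis, methyl cis to the ester) | C/C=C(/[Al](CC(C)C)CC(C)C)C(=O)O[C@@H](CC)c1ccc(OC)c(OC)c1 | intermediate (not isolated)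
7 | (S)-1-(3,4-dimethoxyphenyl)propyl (Z)-2-(hydroxymethyl)but-2-enoate | C/C=C(/CO)C(=O)O[C@@H](CC)c1ccc(OC)c(OC)c1 | intermediate
8 | angelic acid, (Z)-2-methylbut-2-enoic acid | C/C=C(/C)C(=O)O | starting material
9 | (Z)-2-methylbut-2-enoic 2,4,6-trichlorobenzoic anhydride | C/C=C(/C)C(=O)OC(=O)c1c(Cl)cc(Cl)cc1Cl | intermediate (not isolated)
10 | (S)-1-(3,4-dimethoxyphenyl)propyl (Z)-2-{[(Z)-2-methylbut-2-enoyloxy]methyl}but-2-enoate | C/C=C(/C)C(=O)OC/C(=C/C)C(=O)O[C@@H](CC)c1ccc(OC)c(OC)c1 | intermediate
11 | bis(pinacolato)diboron | CC1(C)OB(OC1(C)C)B1OC(C)(C)C(C)(C)O1 | starting material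
12 | (S)-1-[3,4-dimethoxy-5-(4,4,5,5-tetramethyl-1,3,2-dioxaborolan-2-yl)phenyl]propyl (Z)-2-{[(Z)-2-methylbut-2-enoyloxy]methyl}but-2-enoate | C/C=C(/C)C(=O)OC/C(=C/C)C(=O)O[C@@H](CC)c1cc(B2OC(C)(C)C(C)(C)O2)c(OC)c(OC)c1 | intermediate
13 | (S)-1-{3,4-dimethoxy-5-[(4,4,5,5-tetramethyl-1,3,2-dioxaborolan-2-yl)oxy]phenyl}propyl (Z)-2-{[(Z)-2-methylbut-2-enoyloxy]methyl}but-2-enoate | C/C=C(/C)C(=O)OC/C(=C/C)C(=O)O[C@@H](CC)c1cc(OB2OC(C)(C)C(C)(C)O2)c(OC)c(OC)c1 | intermediate (not isolated)
14 | (S)-1-(3-hydroxy-4,5-dimethoxyphenyl)propyl (Z)-2-{[(Z)-2-methylbut-2-enoyloxy]methyl}but-2-enoate | C/C=C(/C)C(=O)OC/C(=C/C)C(=O)O[C@@H](CC)c1cc(O)c(OC)c(OC)c1 | target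
```

## Step count and least certain steps

Total step count: 6. Longest linear sequence: 6 steps (1 → 2 → 5 → 7 → 10 → 12 → 14); 3, 8 and 11 enter as purchased materials.

**Step 5 (key step).**
- **What may go wrong:** slow C–H cleavage at the methoxy-flanked position, because the C4 methoxy methyl prefers to lie in the ring plane on the side of C5–H, so the catalyst may decay before conversion is complete. The HBpin that builds up could also hydroborate the enoates or isomerise them Z→E through iridium hydrides.
- **Fallback:** the oxygen is brought in with the arene. The fallback sets out from 3 and 8 and comes back at 14.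
  - Commercial 3-hydroxy-4,5-dimethoxybenzaldehyde F1 would be silylated (iPr3SiCl, imidazole, DMF) to 4,5-dimethoxy-3-(triisopropylsilyloxy)benzaldehyde F2.
  - Catalytic asymmetric ethylation (Et2Zn, (2S)-3-exo-(dimethylamino)isoborneol, toluene, 0 °C) should give (S)-1-[4,5-dimethoxy-3-(triisopropylsilyloxy)phenyl]propan-1-ol F3.
  - Esterification with 3 as in step 2 (through 4) would give the but-2-ynoate F4.
  - Hydroalumination to the α-alumino enoate F5 and capture by formaldehyde as in step 3 would give the (Z)-2-(hydroxymethyl)but-2-enoate F6.
  - Acylation with 9 as in step 4 would give the silyl-protected target F7.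
  - HF·pyridine buffered with pyridine (THF, 0 °C) would free the phenol to give 14.
  - This costs one step more and a protecting group, but uses no C–H functionalisation.

**Step 3.**
- **What may go wrong:** hydride attack at the ester carbonyl in competition with conjugate addition, which would cleave the benzylic ester; incomplete capture of 6 because monomeric formaldehyde repolymerises; erosion of the alkene geometry through the aluminium allenolate form of 6 if the mixture warms before capture.
- **Fallback:** the fallback sets out from 5 and comes back at 7, with no hydride reductant and no formaldehyde.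
  - Hydrostannation (Bu3SnH, Pd(PPh3)4 as a zerovalent palladium catalyst, THF, 0 °C) should add H and Sn syn, with tin at C2, to give (S)-1-(3,4-dimethoxyphenyl)propyl (E)-2-(tributylstannyl)but-2-enoate F8.
  - Iododestannylation (I2, CH2Cl2, 0 °C) with retention would give (S)-1-(3,4-dimethoxyphenyl)propyl (E)-2-iodobut-2-enoate F9.
  - Stille coupling with Bu3SnCH2OH (Pd(PPh3)4, CuI, dioxane, 60 °C) with retention would give 7.
  - The geometry is carried through three stereospecific events.

**Step 4.**
- **What may go wrong:** Z→E isomerisation of the angeloyl group while it is held as an activated acyl species at 75 °C, and thermal ionisation at the benzylic ester in the presence of the ammonium salt.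
- **Fallback:** the fallback sets out from 7 and 8 and comes back at 10. Mitsunobu esterification (PPh3, DIAD, THF, 0 °C) activates the hydroxyl group of 7, not the acid. The alkoxytriphenylphosphonium angelate F10 forms in the flask and collapses by SN2 attack of angelate at the CH2 carbon. The carbonyl of 8 is never activated and no heating is needed.

**Step 6.**
- **What may go wrong:** epoxidation of the enoates by dioxirane formed from acetone and peroxymonosulfate, over-oxidation of the electron-rich phenol as it forms, and acid-promoted ionisation at the benzylic ester in the acidic medium.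
- **Fallback:** the fallback sets out from 12 and comes back at 14 through 13. The peroxide is replaced by neutral oxygen-atom transfer from an amine oxide: anhydrous Me3NO in CH2Cl2 at room temperature adds to boron and triggers the same aryl shift to 13, which a pH 7 aqueous wash hydrolyses. No peroxy species, acid or acetone is present.

## Further compounds

```
F1 | step 5 | 3-hydroxy-4,5-dimethoxybenzaldehyde | O=Cc1cc(O)c(OC)c(OC)c1
F2 | step 5 | 4,5-dimethoxy-3-(triisopropylsilyloxy)benzaldehyde | O=Cc1cc(O[Si](C(C)C)(C(C)C)C(C)C)c(OC)c(OC)c1
F3 | step 5 | (S)-1-[4,5-dimethoxy-3-(triisopropylsilyloxy)phenyl]propan-1-ol | O[C@@H](CC)c1cc(O[Si](C(C)C)(C(C)C)C(C)C)c(OC)c(OC)c1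
F4 | step 5 | (S)-1-[4,5-dimethoxy-3-(triisopropylsilyloxy)phenyl]propyl but-2-ynoate | CC#CC(=O)O[C@@H](CC)c1cc(O[Si](C(C)C)(C(C)C)C(C)C)c(OC)c(OC)c1
F5 | step 5 | (S)-1-[4,5-dimethoxy-3-(triisopropylsilyloxy)phenyl]propyl (E)-2-(diisobutylalumanyl)but-2-enoate | C/C=C(/[Al](CC(C)C)CC(C)C)C(=O)O[C@@H](CC)c1cc(O[Si](C(C)C)(C(C)C)C(C)C)c(OC)c(OC)c1
F6 | step 5 | (S)-1-[4,5-dimethoxy-3-(triisopropylsilyloxy)phenyl]propyl (Z)-2-(hydroxymethyl)but-2-enoate | C/C=C(/CO)C(=O)O[C@@H](CC)c1cc(O[Si](C(C)C)(C(C)C)C(C)C)c(OC)c(OC)c1
F7 | step 5 | (S)-1-[4,5-dimethoxy-3-(triisopropylsilyloxy)phenyl]propyl (Z)-2-{[(Z)-2-methylbut-2-enoyloxy]methyl}but-2-enoate | C/C=C(/C)C(=O)OC/C(=C/C)C(=O)O[C@@H](CC)c1cc(O[Si](C(C)C)(C(C)C)C(C)C)c(OC)c(OC)c1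
F8 | step 3 | (S)-1-(3,4-dimethoxyphenyl)propyl (E)-2-(tributylstannyl)but-2-enoate | C/C=C(/[Sn](CCCC)(CCCC)CCCC)C(=O)O[C@@H](CC)c1ccc(OC)c(OC)c1
F9 | step 3 | (S)-1-(3,4-dimethoxyphenyl)propyl (E)-2-iodobut-2-enoate | C/C=C(/I)C(=O)O[C@@H](CC)c1ccc(OC)c(OC)c1
F10 | step 4 | {(Z)-2-[(S)-1-(3,4-dimethoxyphenyl)propoxycarbonyl]but-2-enyloxy}triphenylphosphonium (Z)-2-methylbut-2-enoate | C/C=C(/CO[P+](c1ccccc1)(c1ccccc1)c1ccccc1)C(=O)O[C@@H](CC)c1ccc(OC)c(OC)c1.C/C=C(/C)C(=O)[O-]
F0 | step 6 | none | none
A1 | alternative 1 | (Z)-2-{[(Z)-2-methylbut-2-enoyloxy]methyl}but-2-enoic acid | C/C=C(/C)C(=O)OC/C(=C/C)C(=O)O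
A2 | alternative 1 | (E)-3-[3-(tert-butyldimethylsilyloxy)-4,5-dimethoxyphenyl]prop-2-en-1-yl chloride | ClC/C=C/c1cc(O[Si](C)(C)C(C)(C)C)c(OC)c(OC)c1
A3 | alternative 1 | (S)-1-[3-(tert-butyldimethylsilyloxy)-4,5-dimethoxyphenyl]prop-2-en-1-yl (Z)-2-{[(Z)-2-methylbut-2-enoyloxy]methyl}but-2-enoate | C/C=C(/C)C(=O)OC/C(=C/C)C(=O)O[C@@H](C=C)c1cc(O[Si](C)(C)C(C)(C)C)c(OC)c(OC)c1
A4 | alternative 2 | (S)-1-[3-(tert-butyldimethylsilyloxy)-4,5-dimethoxyphenyl]propyl but-2-ynoate | CC#CC(=O)O[C@@H](CC)c1cc(O[Si](C)(C)C(C)(C)C)c(OC)c(OC)c1
A5 | alternative 2 | (S)-1-[3-(tert-butyldimethylsilyloxy)-4,5-dimethoxyphenyl]propyl (Z)-2-(hydroxymethyl)but-2-enoate | C/C=C(/CO)C(=O)O[C@@H](CC)c1cc(O[Si](C)(C)C(C)(C)C)c(OC)c(OC)c1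
A6 | alternative 3 | racemic 1-chloropropyl (Z)-2-{[(Z)-2-methylbut-2-enoyloxy]methyl}but-2-enoate | C/C=C(/C)C(=O)OC/C(=C/C)C(=O)OC(Cl)CC
A7 | alternative 3 | [3-(tert-butyldimethylsilyloxy)-4,5-dimethoxyphenyl]zinc bromide | Br[Zn]c1cc(O[Si](C)(C)C(C)(C)C)c(OC)c(OC)c1
A8 | alternative 3 | (S)-1-[3-(tert-butyldimethylsilyloxy)-4,5-dimethoxyphenyl]propyl (Z)-2-{[(Z)-2-methylbut-2-enoyloxy]methyl}but-2-enoate | C/C=C(/C)C(=O)OC/C(=C/C)C(=O)O[C@@H](CC)c1cc(O[Si](C)(C)C(C)(C)C)c(OC)c(OC)c1
```
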